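The bond between C2 of the γ-pyranone ring and C1′ of the 4-methoxyphenyl ring is the disconnection on which everything rests. The key step exploits the single C2–H of 3,6,7,8-tetramethoxychromone, flanked by ring oxygen O1 and the C3 methoxy oxygen: a TMP-zinc base turns this normally electrophilic β-carbon of the vinylogous ester into a carbon nucleophile, and Negishi coupling of the C2-zinc species with 4-iodoanisole then delivers auranetin in one operation. The precursor is an aryl-free chromone, made in two steps from 2,3,4-trimethoxyphenol, methoxyacetic acid and DMF-DMA.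

Key step: step 3

Remark: the target contains no stereocentre and is achiral, so the request for a single enantiomer is met by the constitution alone.

**Step 1**
Reactants: 1 2,3,4-trimethoxyphenol; 2 methoxyacetic acid
Product: 3 1-(2-hydroxy-3,4,5-trimethoxyphenyl)-2-methoxyethan-1-one
Conditions: BF3·OEt2 (neat, as solvent), 85 °C; aq. NaOAc work-up
Reagents that add atoms: none
Why: Friedel–Crafts acylation by O-acylation and Fries rearrangement should place the methoxyacetyl group at C6 of the phenol, the only free position ortho to the OH and also para to the 3-OMe, where the product is held as a chelated ortho-hydroxy ketone, and BF3 should leave the aryl methyl ethers intact.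

**Step 2**
Reactants: 3 1-(2-hydroxy-3,4,5-trimethoxyphenyl)-2-methoxyethan-1-one
Product: 5 3,6,7,8-tetramethoxy-4H-chromen-4-one, via enaminone 4 (not isolated)
Conditions: DMF-DMA, toluene, 100 °C; concentrate; then conc. HCl, CH2Cl2, 40 °C
Reagents that add atoms: N,N-dimethylformamide dimethyl acetal, COC(OC)N(C)C
Why: Condensation of the α-methylene group with the amide acetal should give the enaminone, and under acid the phenol oxygen adds to its β-carbon and expels dimethylamine (addition–elimination, the enaminone route to chromones), so the α-methoxy group becomes the 3-OMe and the new CH becomes C2.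

**Step 3**
Reactants: 5 3,6,7,8-tetramethoxy-4H-chromen-4-one; 6 4-iodoanisole
Product: 8 auranetin (3,6,7,8-tetramethoxy-2-(4-methoxyphenyl)-4H-chromen-4-one), via bis(chromon-2-yl)zinc 7 (not isolated)
Conditions: TMP2Zn·2MgCl2·2LiCl (0.6 equiv, stock solution), THF, –30 °C to rt; then 6, Pd(dba)2 (cat.), P(2-furyl)3 (cat.), THF, 50 °C
Reagents that add atoms: none
Why: The hindered amide base removes the only acidic proton of the pyranone ring, C2–H, which is acidified by ring oxygen O1, by the C3 methoxy oxygen and by the MgCl2-complexed C4 carbonyl, so that the normally electrophilic C2 becomes a zinc-bound carbon nucleophile. Pd(0) then inserts into the C–I bond of 6, the chromon-2-yl group passes from zinc to palladium, and reductive elimination forms the C2–C1′ bond (Negishi coupling). The closest known reaction type is the zincation of chromones at C2 with TMP-zinc bases followed by Negishi arylation to flavones. No ring is closed and no stereocentre is formed. The step needs site selectivity for C2–H over C5–H and over nucleophilic opening of the pyranone: the C3 methoxy group blocks the C3 site, the non-nucleophilic base and the mild carbon–zinc bond spare the C4 carbonyl, and the iodine of 6 fixes the coupling site para to its methoxy group.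

**Compound list**
1 | 2,3,4-trimethoxyphenol | COc1ccc(O)c(OC)c1OC | starting material
2 | methoxyacetic acid | COCC(=O)O | starting material
3 | 1-(2-hydroxy-3,4,5-trimethoxyphenyl)-2-methoxyethan-1-one | COCC(=O)c1cc(OC)c(OC)c(OC)c1O | intermediate
4 | (Z)-3-(dimethylamino)-1-(2-hydroxy-3,4,5-trimethoxyphenyl)-2-methoxyprop-2-en-1-one (enaminone; geometry of no consequence) | CN(C)/C=C(\OC)C(=O)c1cc(OC)c(OC)c(OC)c1O | intermediate
5 | 3,6,7,8-tetramethoxy-4H-chromen-4-one | COc1coc2c(OC)c(OC)c(OC)cc2c1=O | intermediate
6 | 4-iodoanisole (1-iodo-4-methoxybenzene) | COc1ccc(I)cc1 | starting material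
7 | bis(3,6,7,8-tetramethoxy-4-oxo-4H-chromen-2-yl)zinc | COc1c([Zn]c2oc3c(OC)c(OC)c(OC)cc3c(=O)c2OC)oc2c(OC)c(OC)c(OC)cc2c1=O | intermediate
8 | auranetin, 3,6,7,8-tetramethoxy-2-(4-methoxyphenyl)-4H-chromen-4-one | COc1ccc(-c2oc3c(OC)c(OC)c(OC)cc3c(=O)c2OC)cc1 | target

Total step count: 3
Longest linear sequence: 3 steps (1 → 3 → 5 → 8); 4-iodoanisole 6 enters in the last step.

**Steps most likely to fail**

Step 3. Deprotonation may occur in part at C5–H (peri to the carbonyl and ortho to the 6-OMe), the pyranone ring may be opened by the base, or the chelated zinc species may transmetalate too slowly. The fallback sets out from 5 and uses the natural polarity of C2. Copper-mediated conjugate addition of 4-methoxyphenylmagnesium bromide (CuBr·SMe2, TMSCl, THF, –78 °C) should give the silyl enol ether 3,6,7,8-tetramethoxy-2-(4-methoxyphenyl)-4-(trimethylsilyloxy)-2H-chromene F1 (racemic at C2; the stereocentre is erased again). Dehydrogenation with DDQ in dioxane, by hydride abstraction from the doubly activated C2–H and loss of the silyl group, should lead back to the route at 8.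

Step 1. Acylation may go in part to C5 (para to the 2-OMe), stall at the aryl ester, or be accompanied by Lewis-acid cleavage of a methyl ether. The fallback sets out from 1 and replaces electrophilic substitution by directed ortho-metalation. MOM protection (MOMCl, iPr2NEt, CH2Cl2) should give 1,2,3-trimethoxy-4-(methoxymethoxy)benzene F2. Lithiation ortho to the OMOM group (n-BuLi, TMEDA, THF, 0 °C) and acylation with N-methoxy-N-methyl-2-methoxyacetamide should give 2-methoxy-1-[3,4,5-trimethoxy-2-(methoxymethoxy)phenyl]ethan-1-one F3. Removal of the MOM group (HCl, MeOH, rt) returns to the route at 3.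

Step 2. The amide acetal may O-methylate the phenol, or condensation at the α-alkoxy methylene group may be sluggish. The fallback sets out from 3 and uses a Claisen formylation instead. Ethyl formate and NaH (THF, 0 °C to rt) should give (E)-3-hydroxy-1-(2-hydroxy-3,4,5-trimethoxyphenyl)-2-methoxyprop-2-en-1-one F4, in equilibrium with its cyclic 2-hydroxychromanone form. Acid-catalysed cyclodehydration (cat. HCl, AcOH, 80 °C) returns to the route at 5.

**Further compounds**
F1 | step 3 | 3,6,7,8-tetramethoxy-2-(4-methoxyphenyl)-4-(trimethylsilyloxy)-2H-chromene (racemic) | COc1ccc(C2Oc3c(OC)c(OC)c(OC)cc3C(O[Si](C)(C)C)=C2OC)cc1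
F2 | step 1 | 1,2,3-trimethoxy-4-(methoxymethoxy)benzene | COCOc1ccc(OC)c(OC)c1OC
F3 | step 1 | 2-methoxy-1-[3,4,5-trimethoxy-2-(methoxymethoxy)phenyl]ethan-1-one | COCC(=O)c1cc(OC)c(OC)c(OC)c1OCOC
F4 | step 2 | (E)-3-hydroxy-1-(2-hydroxy-3,4,5-trimethoxyphenyl)-2-methoxyprop-2-en-1-one | O/C=C(/OC)C(=O)c1cc(OC)c(OC)c(OC)c1O
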